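**Plan**
- Retrosynthetic cuts: the C3–C1′ bond to the dienyl chain (Suzuki coupling), the C6 acetate and the masks on the C5 oxygen and carboxyl, the C5–O bond (enolate oxidation), the C4a–C5 bond (enolate SNAr, the ring-closing cut), and the C7–C7a bond (pyridyl Grignard plus a citramalate acylal).
- Forward order: the pyridine ring is bought; C7–C7a is made first, the cyclopentanone ring is then closed through C4a–C5 and C5 is oxygenated in the same flask; the side chain is joined in the penultimate step.
- Enabling feature: C4a is para to N2 and ortho to the C7 carbonyl, so a chloride there is an SNAr leaving group; C5 is α to the ester carbonyl; the C5 carboxyl and the C6 oxygen are cis on the five-membered ring, so one acetal carbon can tie them into a six-membered acylal.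
- Stereochemistry: C6 comes from (S)-citramalic acid; C5 follows from the cis fusion of that acylal (oxygen enters trans to the C6 oxygen); C5′ comes from (S)-2-methylbutan-1-ol; both E alkenes come from Wittig and boron-Wittig olefinations.

Key step: step 4

Remark: locants C1–C7a of the target's cyclopenta[c]pyridine core are used for all intermediates; keto acid 6 is drawn open-chain, and any lactol tautomer is assumed to react through the open form.

**Step 1**
Reactants: 1 (S)-citramalic acid
Product: 2 2-[(4S)-2,2,4-trimethyl-5-oxo-1,3-dioxolan-4-yl]acetic acid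
Conditions: 2,2-dimethoxypropane, TsOH·H2O (cat.), acetone, rt
Reagents that add atoms: 2,2-dimethoxypropane, COC(C)(C)OC
Why: Acid-catalysed transketalisation should close the five-membered dioxolanone on the α-hydroxy acid unit in preference to the six-membered alternative, leaving the CH2CO2H arm free and the quaternary stereocentre untouched.

**Step 2**
Reactants: 2 2-[(4S)-2,2,4-trimethyl-5-oxo-1,3-dioxolan-4-yl]acetic acid; 3 5-bromo-2,4-dichloropyridine
Product: 6 (3S)-4-(4,6-dichloropyridin-3-yl)-3-hydroxy-3-methyl-4-oxobutanoic acid, via (4,6-dichloropyridin-3-yl)magnesium chloride 4 (not isolated), via dioxolan-4-ol adduct 5 (not isolated)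
Conditions: 3, i-PrMgCl·LiCl, THF, −15 °C; added to the ClMg carboxylate of 2 (i-PrMgCl·LiCl, THF, −40 °C); −40 → 0 °C; cold 1 M HCl
Reagents that add atoms: none
Why: Bromine–magnesium exchange gives the pyridyl Grignard, and its addition to the acylal carbonyl (Grignard acylation; the carboxylate arm is inert) should stop at a cyclic magnesium hemiketal that releases acetone and the α-hydroxy ketone only on acidic work-up, with C6 untouched.

**Step 3**
Reactants: 6 (3S)-4-(4,6-dichloropyridin-3-yl)-3-hydroxy-3-methyl-4-oxobutanoic acid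
Product: 7 (6S)-6-(4,6-dichloropyridine-3-carbonyl)-2,2,6-trimethyl-1,3-dioxan-4-one
Conditions: 2-methoxypropene, PPTS (cat.), CH2Cl2, 0 °C → rt
Reagents that add atoms: 2-methoxypropene, COC(C)=C
Why: Acid-catalysed ketalisation with the enol ether should tie the carboxyl group and the tertiary C6 hydroxyl into a 2,2-dimethyl-1,3-dioxan-4-one, which removes the free alkoxide that could arylate through oxygen and installs the tether that later controls C5.

**Step 4**
Reactants: 7 (6S)-6-(4,6-dichloropyridine-3-carbonyl)-2,2,6-trimethyl-1,3-dioxan-4-one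
Product: 9 (5R,6S)-3-chloro-5,6-dihydroxy-6-methyl-7-oxo-6,7-dihydro-5H-cyclopenta[c]pyridine-5-carboxylic acid as its cis-fused isopropylidene acylal between CO2H and 6-OH (5-OH free), via tricyclic C5–H acylal 8 (not isolated)
Conditions: LiHMDS (2.3 equiv), THF, −78 → −40 °C; then 2-(phenylsulfonyl)-3-phenyloxaziridine, −78 °C; AcOH
Reagents that add atoms: 2-(phenylsulfonyl)-3-phenyloxaziridine, O=S(=O)(N1OC1c1ccccc1)c1ccccc1
Why: LiHMDS turns the dioxanone into its lithium enolate, whose α-carbon (C5) adds ipso to the chlorine-bearing pyridine carbon (the future C4a), activated by the para ring nitrogen and the ortho ketone, and chloride leaves from the Meisenheimer adduct; this is an intramolecular enolate SNAr (transition-metal-free α-arylation), the reaction type known for ester, lactone and amide enolates on 2- and 4-halopyridines. The cyclopentanone closes in a 5-exo-trig mode and must be cis-fused to the acylal ring, because the aryl group is delivered by the carbonyl arm on C6. Acylal 8 is more acidic than 7 and should be deprotonated at once by the second equivalent of base to a planar, pyridine-conjugated enolate, which the N-sulfonyloxaziridine hydroxylates (Davis oxidation). The new stereocentre C5 is set by the tether: oxygen can only enter on the face that keeps the five/six ring fusion cis, which puts C5–OH trans to the C6 oxygen and the carboxyl carbon cis to it, while C6 is carried over from citramalic acid. The step needs carbon and not oxygen arylation (7 has no C6 alkoxide), attack at the 4- and not the 6-chloride (only the former is within reach of the tether), no ketone enolate (C6 is quaternary) and no β-elimination (the endocyclic C6–O bond of the dioxanone enolate is poorly aligned with the π system at −78 °C, and the oxidant is added as soon as the ring has closed).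

**Step 5**
Reactants: 9 the 5-hydroxy tricyclic acylal
Product: 10 5-O-triethylsilyl ether of 9
Conditions: TESOTf, 2,6-lutidine, CH2Cl2, −78 → 0 °C
Reagents that add atoms: triethylsilyl trifluoromethanesulfonate, CC[Si](CC)(CC)OS(=O)(=O)C(F)(F)F
Why: Silylation with a silyl triflate should cap the only free hydroxyl, the hindered tertiary C5–OH, so that the two tertiary oxygens stay differentiated once the acylal is opened.

**Step 6**
Reactants: 10 5-O-triethylsilyl tricyclic acylal
Product: 11 methyl (5R,6S)-3-chloro-6-hydroxy-6-methyl-7-oxo-5-[(triethylsilyl)oxy]-6,7-dihydro-5H-cyclopenta[c]pyridine-5-carboxylate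
Conditions: K2CO3 (cat.), MeOH, 0 °C, short contact
Reagents that add atoms: methanol, CO
Why: Base-catalysed methanolysis (transesterification) at the activated acylal carbonyl should give the methyl ester while the expelled hemiketal loses acetone to free the C6 hydroxyl; the trans arrangement of C5–OSi and C6–OH prevents silyl migration.

**Step 7**
Reactants: 11 the C6-hydroxy methyl ester
Product: 12 methyl (5R,6S)-6-acetoxy-3-chloro-6-methyl-7-oxo-5-[(triethylsilyl)oxy]-6,7-dihydro-5H-cyclopenta[c]pyridine-5-carboxylate
Conditions: Ac2O, DMAP, Et3N, CH2Cl2, 25–40 °C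
Reagents that add atoms: acetic anhydride, CC(=O)OC(C)=O
Why: DMAP-catalysed acylation should acetylate the single free hydroxyl, the tertiary α-ketol at C6, with no stereocentre affected.

**Step 8**
Reactants: 13 (S)-2-methylbutan-1-ol
Product: 15 (2E,4S)-2,4-dimethylhex-2-enal, via (S)-2-methylbutanal 14 (not isolated)
Conditions: TEMPO (cat.), KBr (cat.), NaOCl, NaHCO3, CH2Cl2/H2O, 0 °C; dried organic phase, then Ph3P=C(Me)CHO, PhMe, 80 °C
Reagents that add atoms: 2-(triphenyl-λ5-phosphanylidene)propanal, CC(C=O)=P(c1ccccc1)(c1ccccc1)c1ccccc1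
Why: Buffered Anelli oxidation gives the configurationally labile aldehyde, and Wittig olefination with the stabilised formyl ylide should convert it into the (E)-enal without touching the α-stereocentre.

**Step 9**
Reactants: 15 (2E,4S)-2,4-dimethylhex-2-enal
Product: 16 2-[(1E,3E,5S)-3,5-dimethylhepta-1,3-dien-1-yl]-4,4,5,5-tetramethyl-1,3,2-dioxaborolane
Conditions: CH2(Bpin)2, LiTMP, THF, 0 °C; then 15, −78 °C → rt
Reagents that add atoms: bis(4,4,5,5-tetramethyl-1,3,2-dioxaborolan-2-yl)methane, CC1(C)OB(CB2OC(C)(C)C(C)(C)O2)OC1(C)C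
Why: In this boron-Wittig olefination the lithiated geminal bis(boronate) adds 1,2 to the aldehyde and syn B–O elimination should give the (E)-alkenyl boronate, so the diene is (1E,3E) with C5 unchanged.

**Step 10**
Reactants: 12 the C3-chloro acetate; 16 the dienyl boronate
Product: 17 methyl (5R,6S)-6-acetoxy-3-[(1E,3E,5S)-3,5-dimethylhepta-1,3-dien-1-yl]-6-methyl-7-oxo-5-[(triethylsilyl)oxy]-6,7-dihydro-5H-cyclopenta[c]pyridine-5-carboxylate
Conditions: XPhos Pd G3 (cat.), K3PO4, THF/H2O, 40 °C
Reagents that add atoms: none
Why: Suzuki–Miyaura coupling at the C3–Cl bond (α to nitrogen, para to the acyl group) should proceed with retention of alkene geometry, and with C5–OH silylated the mild base cannot trigger retro-aldol cleavage.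

**Step 11**
Reactants: 17 the silyl-protected coupling product
Product: 18 methyl (5R,6S)-6-acetoxy-3-[(1E,3E,5S)-3,5-dimethylhepta-1,3-dien-1-yl]-5-hydroxy-6-methyl-7-oxo-6,7-dihydro-5H-cyclopenta[c]pyridine-5-carboxylate (CNP0483502.1)
Conditions: HF·pyridine, pyridine, THF, 0 °C → rt
Reagents that add atoms: none
Why: Fluoride-mediated desilylation should remove the triethylsilyl ether without touching the acetate, the ester or the diene, and the trans relationship of C5–OH and C6–OAc rules out acetyl migration.

**Compound list**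
1 | (S)-citramalic acid | C[C@](O)(CC(=O)O)C(=O)O | starting material
2 | 2-[(4S)-2,2,4-trimethyl-5-oxo-1,3-dioxolan-4-yl]acetic acid | C[C@@]1(CC(=O)O)OC(C)(C)OC1=O | intermediate
3 | 5-bromo-2,4-dichloropyridine | Clc1cc(Cl)c(Br)cn1 | starting material
4 | (4,6-dichloropyridin-3-yl)magnesium chloride (LiCl complex) | Clc1cc(Cl)c([Mg]Cl)cn1 | intermediate
5 | 2-[(4S)-5-(4,6-dichloropyridin-3-yl)-5-hydroxy-2,2,4-trimethyl-1,3-dioxolan-4-yl]acetic acid, present as its magnesium salt, hemiketal carbon unassigned | Clc1cc(Cl)c(cn1)C2(O)OC(C)(C)O[C@@]2(C)CC(=O)O | intermediate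
6 | (3S)-4-(4,6-dichloropyridin-3-yl)-3-hydroxy-3-methyl-4-oxobutanoic acid | Clc1cc(Cl)c(cn1)C(=O)[C@@](C)(O)CC(=O)O | intermediate
7 | (6S)-6-(4,6-dichloropyridine-3-carbonyl)-2,2,6-trimethyl-1,3-dioxan-4-one | Clc1cc(Cl)c(cn1)C(=O)[C@@]2(C)OC(C)(C)OC(=O)C2 | intermediate
8 | (5S,6S)-3-chloro-6-hydroxy-6-methyl-7-oxo-6,7-dihydro-5H-cyclopenta[c]pyridine-5-carboxylic acid as its cis-fused isopropylidene acylal (2,2-dimethyl-1,3-dioxan-4-one; ring O on C6, lactone C=O on C5, H on C5); present as its lithium enolate | Clc1cc2c(cn1)C(=O)[C@@]3(C)OC(C)(C)OC(=O)[C@@H]23 | intermediate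
9 | (5R,6S)-3-chloro-5,6-dihydroxy-6-methyl-7-oxo-6,7-dihydro-5H-cyclopenta[c]pyridine-5-carboxylic acid as its cis-fused isopropylidene acylal between CO2H and 6-OH; 5-OH free | Clc1cc2c(cn1)C(=O)[C@@]3(C)OC(C)(C)OC(=O)[C@@]23O | intermediate
10 | 5-O-triethylsilyl ether of 9 | Clc1cc2c(cn1)C(=O)[C@@]3(C)OC(C)(C)OC(=O)[C@@]23O[Si](CC)(CC)CC | intermediate
11 | methyl (5R,6S)-3-chloro-6-hydroxy-6-methyl-7-oxo-5-[(triethylsilyl)oxy]-6,7-dihydro-5H-cyclopenta[c]pyridine-5-carboxylate | Clc1cc2c(cn1)C(=O)[C@@](C)(O)[C@@]2(O[Si](CC)(CC)CC)C(=O)OC | intermediate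
12 | methyl (5R,6S)-6-acetoxy-3-chloro-6-methyl-7-oxo-5-[(triethylsilyl)oxy]-6,7-dihydro-5H-cyclopenta[c]pyridine-5-carboxylate | Clc1cc2c(cn1)C(=O)[C@@](C)(OC(C)=O)[C@@]2(O[Si](CC)(CC)CC)C(=O)OC | intermediate
13 | (S)-2-methylbutan-1-ol | CC[C@H](C)CO | starting material
14 | (S)-2-methylbutanal | CC[C@H](C)C=O | intermediate
15 | (2E,4S)-2,4-dimethylhex-2-enal | CC[C@H](C)/C=C(C)/C=O | intermediate
16 | 2-[(1E,3E,5S)-3,5-dimethylhepta-1,3-dien-1-yl]-4,4,5,5-tetramethyl-1,3,2-dioxaborolane | CC[C@H](C)/C=C(C)/C=C/B1OC(C)(C)C(C)(C)O1 | intermediate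
17 | methyl (5R,6S)-6-acetoxy-3-[(1E,3E,5S)-3,5-dimethylhepta-1,3-dien-1-yl]-6-methyl-7-oxo-5-[(triethylsilyl)oxy]-6,7-dihydro-5H-cyclopenta[c]pyridine-5-carboxylate | CC[C@H](C)/C=C(C)/C=C/c1cc2c(cn1)C(=O)[C@@](C)(OC(C)=O)[C@@]2(O[Si](CC)(CC)CC)C(=O)OC | intermediate
18 | methyl (5R,6S)-6-acetoxy-3-[(1E,3E,5S)-3,5-dimethylhepta-1,3-dien-1-yl]-5-hydroxy-6-methyl-7-oxo-6,7-dihydro-5H-cyclopenta[c]pyridine-5-carboxylate | CC[C@H](C)/C=C(C)/C=C/c1cc2c(cn1)C(=O)[C@@](C)(OC(C)=O)[C@@]2(O)C(=O)OC | target

**Count**
Total steps: 11. Longest linear sequence: 9 (steps 1–7, 10, 11 from (S)-citramalic acid).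

**Steps most likely to fail**

1. Step 4. The cyclised, doubly stabilised enolate may be lost before oxygen transfer, either by ring-opening β-elimination of the acetal oxygen or by addition to the sulfonimine by-product, and oxygen transfer to so hindered an enolate may stall. The fallback sets out from 8 and comes back at 9. The ring closure is quenched with acetic acid and 8 is isolated. Soft enolisation with TMSOTf/Et3N in CH2Cl2 at 0 °C gives the trimethylsilyl ketene acetal of 8, F1. Rubottom oxidation with dimethyldioxirane in acetone at −40 → 0 °C should epoxidise it on the face that keeps the ring fusion cis and, after silyl shift, give the 5-O-trimethylsilyl ether of 9, F2. Aqueous citric acid in THF then frees 9. No free enolate carrying a β-leaving group is involved in the oxidation.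

2. Step 2. Addition of the electron-poor, ortho-chlorinated pyridyl Grignard to the hindered acylal carbonyl may be slow, so that the Grignard decays by pyridyne formation or the adduct collapses early and takes up a second aryl group. The fallback sets out from 2 and comes back at 6. The dioxolanone is opened with the chloromagnesium amide of N,O-dimethylhydroxylamine (MeNHOMe·HCl, i-PrMgCl, THF, −20 °C) to (3S)-3-hydroxy-4-[methoxy(methyl)amino]-3-methyl-4-oxobutanoic acid, F3. Excess Grignard 4 then adds once to the alkoxide-chelated N-methoxy-N-methylamide and gives 6 after acidic work-up.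

3. Step 3. Closure of the hindered, electron-poor tertiary hydroxyl onto the mixed ketal may be incomplete, or the γ-keto acid may drain into its lactol manifold under equilibrating acid. The fallback sets out from 6 and comes back at 7. Silylation with TMSOTf/Et3N in CH2Cl2 at 0 °C gives trimethylsilyl (3S)-4-(4,6-dichloropyridin-3-yl)-3-methyl-4-oxo-3-[(trimethylsilyl)oxy]butanoate, F4. Acetone with catalytic TMSOTf in CH2Cl2 at −78 °C (silyl-transfer ketalisation under kinetic control) should then close the dioxanone to 7.

**Further compounds**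
F1 | step 4 | trimethylsilyl ketene acetal of 8 (6S; C5=C(OSiMe3) within the dioxane ring) | Clc1cc2c(cn1)C(=O)[C@@]3(C)OC(C)(C)OC(O[Si](C)(C)C)=C23
F2 | step 4 | 5-O-trimethylsilyl ether of 9 (5R,6S) | Clc1cc2c(cn1)C(=O)[C@@]3(C)OC(C)(C)OC(=O)[C@@]23O[Si](C)(C)C
F3 | step 2 | (3S)-3-hydroxy-4-[methoxy(methyl)amino]-3-methyl-4-oxobutanoic acid | CON(C)C(=O)[C@@](C)(O)CC(=O)O
F4 | step 3 | trimethylsilyl (3S)-4-(4,6-dichloropyridin-3-yl)-3-methyl-4-oxo-3-[(trimethylsilyl)oxy]butanoate | Clc1cc(Cl)c(cn1)C(=O)[C@@](C)(O[Si](C)(C)C)CC(=O)O[Si](C)(C)C
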